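**Plan**

- Feature and first cut: in 3,4-dihydrocoumarin numbering (primes for the second half) the outer ring C2–O1–C8a–C4a–C4–C3'–C2'–O1'–C8a'–C4a'–C4'–C3 of the lactone–cyclobutane–lactone core has twelve members and is bridged only by C3–C4 and C3'–C4'. Cutting these two bonds opens the cyclobutane and both six-membered lactones and leaves a Z,Z head-to-tail diolide of two pyrano-fused cis-cinnamate units.
- Further cuts: the C4=C3' alkene is traced back to an alkyne, the ester C2–O1 is opened (macrolactonisation in the forward sense), and the ester C2'–O1' is cut into an O-silylated arylpropiolic acid and ring-opened seselin. Both pieces come from one chromene aldehyde made from 2,4-dihydroxybenzaldehyde and 3-methylbut-2-enal.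
- Forward order of rings: pyran ring (chromene annulation), then the twelve-membered ring (closed with one alkyne in it, then semi-hydrogenated), and last the cyclobutane together with both six-membered lactones.
- Two rules shape the sequence: a phenol is never set free cis to an acyl group (it would close to seselin), and the ring is never closed with two alkynes in it (two linear Ar–C≡C–C(=O) units joined by planar aryl esters should not span twelve ring atoms without twisting both esters out of conjugation).
- Stereochemistry: the Z geometry of C3=C4' is inherited from the lactone ring of seselin and that of C4=C3' comes from syn hydrogenation. C3, C4, C3' and C4' are set together in the photocycloaddition, all-cis through the two Z alkenes and the cis ring fusions, and in absolute sense through the chiral Lewis acid.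

Key step: step 10

Assumption: the Lewis acid built from (S)-diphenylprolinol is taken to give the (3S,4R,3'S,4'R) product; should it favour the mirror image, the (R)-prolinol-derived catalyst is used with everything else unchanged.

**Step 1**
Reactants: 1 2,4-dihydroxybenzaldehyde; 2 3-methylbut-2-enal
Product: 3 5-hydroxy-2,2-dimethyl-2H-chromene-6-carbaldehyde
Conditions: pyridine, 140 °C, sealed tube
Reagents that add atoms: none
Why: Pyridine-mediated chromene annulation (condensation of the enal at C3 followed by oxa-6π electrocyclisation) should occur between the two oxygens and through the free 4-OH, because the 2-OH is held in a hydrogen bond to the formyl group, the regiochemistry established for 2,4-dihydroxybenzaldehyde and its acetophenone analogue.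

**Step 2**
Reactants: 3 5-hydroxy-2,2-dimethyl-2H-chromene-6-carbaldehyde
Product: 4 5-[(tert-butyldimethylsilyl)oxy]-2,2-dimethyl-2H-chromene-6-carbaldehyde
Conditions: TBSCl, imidazole, DMF, 40 °C
Reagents that add atoms: tert-butyldimethylsilyl chloride, CC(C)(C)[Si](C)(C)Cl
Why: Standard imidazole-promoted silylation of a phenol masks the acidic OH for the organolithium step and leaves a group that fluoride removes later without acid or strong base.

**Step 3**
Reactants: 4 5-[(tert-butyldimethylsilyl)oxy]-2,2-dimethyl-2H-chromene-6-carbaldehyde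
Product: 5 tert-butyl{[6-(2,2-dibromoethenyl)-2,2-dimethyl-2H-chromen-5-yl]oxy}dimethylsilane
Conditions: CBr4, PPh3, CH2Cl2, 0 °C
Reagents that add atoms: carbon tetrabromide, BrC(Br)(Br)Br
Why: Ramirez dibromo-olefination, the first stage of the Corey–Fuchs sequence, converts an aromatic aldehyde reliably into the 1,1-dibromoalkene with the ylide formed in the flask.

**Step 4**
Reactants: 5 tert-butyl{[6-(2,2-dibromoethenyl)-2,2-dimethyl-2H-chromen-5-yl]oxy}dimethylsilane
Product: 8 3-{5-[(tert-butyldimethylsilyl)oxy]-2,2-dimethyl-2H-chromen-6-yl}prop-2-ynoic acid, via lithium acetylide 6 (not isolated), via lithium carboxylate 7 (not isolated)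
Conditions: n-BuLi (2.2 equiv), THF, −78 °C; CO2, −78 °C to rt; aq. HCl to pH 3
Reagents that add atoms: carbon dioxide, O=C=O
Why: In the second stage of the Corey–Fuchs sequence, bromine–lithium exchange and elimination give the lithium acetylide, which is carboxylated by CO2 to the arylpropiolic acid, whose linear alkyne keeps the acyl carbon out of reach of the ortho oxygen.

**Step 5**
Reactants: 3 5-hydroxy-2,2-dimethyl-2H-chromene-6-carbaldehyde
Product: 10 seselin (8,8-dimethyl-2H,8H-pyrano[2,3-f]chromen-2-one), via ethyl hydroxycinnamate 9 (not isolated)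
Conditions: Ph3P=CHCO2Et, PhNEt2, reflux
Reagents that add atoms: ethyl (triphenylphosphoranylidene)acetate, CCOC(=O)C=P(c1ccccc1)(c1ccccc1)c1ccccc1
Why: Wittig olefination with a stabilised ylide followed by thermal E/Z equilibration and lactonisation in refluxing diethylaniline is the classical route from salicylaldehydes to coumarins, and the lactone ring locks this cinnamate unit in the Z geometry.

**Step 6**
Reactants: 10 seselin; 8 3-{5-[(tert-butyldimethylsilyl)oxy]-2,2-dimethyl-2H-chromen-6-yl}prop-2-ynoic acid
Product: 13 (Z)-3-{5-[(3-{5-[(tert-butyldimethylsilyl)oxy]-2,2-dimethyl-2H-chromen-6-yl}prop-2-ynoyl)oxy]-2,2-dimethyl-2H-chromen-6-yl}prop-2-enoic acid, via dipotassium coumarinate 11 (not isolated), via acid chloride 12 (not isolated)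
Conditions: 8: Me2C=C(Cl)NMe2, CH2Cl2, 0 °C to rt, then evaporation; 10: KOtBu (2 equiv), H2O (1 equiv), THF, 0 °C to rt; then 12 in THF, −40 to 0 °C; cold aq. HCl to pH 3
Reagents that add atoms: water, O
Why: Saponification of the lactone gives the Z-configured phenoxide–carboxylate, whose phenoxide is the more basic and more nucleophilic anion and should be O-acylated by the acid chloride (Schotten–Baumann-type acylation of a coumarinate, as in the classical preparations of O-alkyl and O-acyl coumarinic acids); the Z geometry is carried over from the ring and the acylated oxygen can no longer relactonise.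

**Step 7**
Reactants: 13 (Z)-3-{5-[(3-{5-[(tert-butyldimethylsilyl)oxy]-2,2-dimethyl-2H-chromen-6-yl}prop-2-ynoyl)oxy]-2,2-dimethyl-2H-chromen-6-yl}prop-2-enoic acid
Product: 14 (Z)-3-(5-{[3-(5-hydroxy-2,2-dimethyl-2H-chromen-6-yl)prop-2-ynoyl]oxy}-2,2-dimethyl-2H-chromen-6-yl)prop-2-enoic acid
Conditions: TBAF, AcOH (1:1), THF, 0 °C
Reagents that add atoms: none
Why: Fluoride-induced cleavage of the aryl silyl ether, buffered with acetic acid so that the aryl propiolate survives, frees a phenol that stands next to the alkyne and not cis to an acyl group, so no six-membered lactone can form.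

**Step 8**
Reactants: 14 (Z)-3-(5-{[3-(5-hydroxy-2,2-dimethyl-2H-chromen-6-yl)prop-2-ynoyl]oxy}-2,2-dimethyl-2H-chromen-6-yl)prop-2-enoic acid
Product: 16 ene–yne diolide (twelve-membered head-to-tail diester with one Z-propenoate and one propynoate bridge), via mixed anhydride 15 (not isolated)
Conditions: MNBA (2-methyl-6-nitrobenzoic anhydride), DMAP (cat.), Et3N, CH2Cl2 (1 mM), syringe-pump addition, rt
Reagents that add atoms: none
Why: Shiina macrolactonisation under high dilution should let the mixed anhydride of the Z-acid acylate the remote phenol, because neither end can form a six-membered lactone and a ring holding only one linear alkyne unit can close once the aryl propiolate takes its s-cis ester conformation.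

**Step 9**
Reactants: 16 ene–yne diolide
Product: 17 Z,Z-diolide (twelve-membered head-to-tail diolide of (Z)-3-(5-hydroxy-2,2-dimethyl-2H-chromen-6-yl)prop-2-enoic acid)
Conditions: H2 (1 atm, 1 equiv), Pd/CaCO3 poisoned with Pb(OAc)2, quinoline, EtOAc, rt
Reagents that add atoms: none
Why: Lindlar semi-hydrogenation delivers both hydrogens to one face of the ynoate on the poisoned Pd surface and so gives the second Z-enoate, while the pyran alkenes and the existing Z-alkene should stay untouched when uptake is stopped at one equivalent.

**Step 10**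
Reactants: 17 Z,Z-diolide
Product: 18 CNP0167575.1, the (3S,4R,3'S,4'R) syn head-to-tail cyclobutane dimer of seselin with all four cyclobutane hydrogens cis
Conditions: oxazaborolidine from (S)-α,α-diphenylprolinol and 2,4,6-trifluorophenylboronic acid (50 mol%), AlBr3 (50 mol%), CH2Cl2, −75 °C, hν (366 nm)
Reagents that add atoms: none
Why: Proposed new method: the AlBr3-activated oxazaborolidine is expected to bind one ester carbonyl of 17 and shift the absorption of that cis-cinnamate to longer wavelength, so that 366 nm light excites only the complex; the excited alkene then bonds C3 to C4 of the facing cinnamate and leaves a 1,4-diradical at benzylic C4' and α-carbonyl C3' that couples to the cyclobutane. The closest known reactions are [2+2] photocycloadditions of coumarins and cinnamate esters under chiral Lewis acid control and the intramolecular photodimerisation of tethered cinnamates to cinnamophanes; a transannular version on a macrocyclic diolide has no precedent. Lactone ring A (O1–C2–C3–C4–C4a–C8a) closes 6-exo-trig through the first bond C3–C4, and the second bond C3'–C4' closes the cyclobutane by radical–radical coupling and, being shared, lactone ring B (O1'–C2'–C3'–C4'–C4a'–C8a') at the same time. C3, C4, C3' and C4' are set together: both alkenes are Z and add suprafacially and both six/four ring fusions must be cis, so all four hydrogens end on one face, while the absolute sense is set by the chiral Lewis acid, which is expected to select one of the two helical, C2-symmetric conformers of the macrocycle. The step needs head-to-tail regioselectivity, which the twelve-membered ring enforces because it allows no other pairing of the alkenes, and retention of both Z geometries up to ring closure, which the short transannular tether should secure by hindering rotation in the diradical; the saturated lactones of 18 no longer absorb at 366 nm, so the product should not revert.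

**Compound list**

1 | 2,4-dihydroxybenzaldehyde | O=Cc1ccc(O)cc1O | starting material
2 | 3-methylbut-2-enal | CC(C)=CC=O | starting material
3 | 5-hydroxy-2,2-dimethyl-2H-chromene-6-carbaldehyde | O=Cc1ccc2OC(C)(C)C=Cc2c1O | intermediate
4 | 5-[(tert-butyldimethylsilyl)oxy]-2,2-dimethyl-2H-chromene-6-carbaldehyde | O=Cc1ccc2OC(C)(C)C=Cc2c1O[Si](C)(C)C(C)(C)C | intermediate
5 | tert-butyl{[6-(2,2-dibromoethenyl)-2,2-dimethyl-2H-chromen-5-yl]oxy}dimethylsilane | BrC(Br)=Cc1ccc2OC(C)(C)C=Cc2c1O[Si](C)(C)C(C)(C)C | intermediate
6 | ({5-[(tert-butyldimethylsilyl)oxy]-2,2-dimethyl-2H-chromen-6-yl}ethynyl)lithium | [Li]C#Cc1ccc2OC(C)(C)C=Cc2c1O[Si](C)(C)C(C)(C)C | intermediate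
7 | lithium 3-{5-[(tert-butyldimethylsilyl)oxy]-2,2-dimethyl-2H-chromen-6-yl}prop-2-ynoate | [Li+].[O-]C(=O)C#Cc1ccc2OC(C)(C)C=Cc2c1O[Si](C)(C)C(C)(C)C | intermediate
8 | 3-{5-[(tert-butyldimethylsilyl)oxy]-2,2-dimethyl-2H-chromen-6-yl}prop-2-ynoic acid | OC(=O)C#Cc1ccc2OC(C)(C)C=Cc2c1O[Si](C)(C)C(C)(C)C | intermediate
9 | ethyl 3-(5-hydroxy-2,2-dimethyl-2H-chromen-6-yl)prop-2-enoate (E/Z mixture) | CCOC(=O)C=Cc1ccc2OC(C)(C)C=Cc2c1O | intermediate
10 | seselin (8,8-dimethyl-2H,8H-pyrano[2,3-f]chromen-2-one) | O=C1C=Cc2ccc3OC(C)(C)C=Cc3c2O1 | intermediate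
11 | dipotassium (Z)-3-(2,2-dimethyl-5-oxido-2H-chromen-6-yl)prop-2-enoate | [K+].[K+].[O-]C(=O)/C=C\c1ccc2OC(C)(C)C=Cc2c1[O-] | intermediate
12 | 3-{5-[(tert-butyldimethylsilyl)oxy]-2,2-dimethyl-2H-chromen-6-yl}prop-2-ynoyl chloride | ClC(=O)C#Cc1ccc2OC(C)(C)C=Cc2c1O[Si](C)(C)C(C)(C)C | intermediate
13 | (Z)-3-{5-[(3-{5-[(tert-butyldimethylsilyl)oxy]-2,2-dimethyl-2H-chromen-6-yl}prop-2-ynoyl)oxy]-2,2-dimethyl-2H-chromen-6-yl}prop-2-enoic acid | OC(=O)/C=C\c1ccc2OC(C)(C)C=Cc2c1OC(=O)C#Cc1ccc2OC(C)(C)C=Cc2c1O[Si](C)(C)C(C)(C)C | intermediate
14 | (Z)-3-(5-{[3-(5-hydroxy-2,2-dimethyl-2H-chromen-6-yl)prop-2-ynoyl]oxy}-2,2-dimethyl-2H-chromen-6-yl)prop-2-enoic acid | OC(=O)/C=C\c1ccc2OC(C)(C)C=Cc2c1OC(=O)C#Cc1ccc2OC(C)(C)C=Cc2c1O | intermediate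
15 | mixed anhydride of 14 (at its Z-propenoic acid) with 2-methyl-6-nitrobenzoic acid | Cc1cccc([N+](=O)[O-])c1C(=O)OC(=O)/C=C\c1ccc2OC(C)(C)C=Cc2c1OC(=O)C#Cc1ccc2OC(C)(C)C=Cc2c1O | intermediate
16 | ene–yne diolide: twelve-membered head-to-tail diester in which the (Z)-propenoyl group of one 2,2-dimethyl-2H-chromen-5-ol unit acylates O5 of the other, whose propynoyl group acylates O5 of the first | O=C1/C=C\c2ccc3OC(C)(C)C=Cc3c2OC(=O)C#Cc2ccc3OC(C)(C)C=Cc3c2O1 | intermediate
17 | Z,Z twelve-membered head-to-tail diolide of (Z)-3-(5-hydroxy-2,2-dimethyl-2H-chromen-6-yl)prop-2-enoic acid | O=C1/C=C\c2ccc3OC(C)(C)C=Cc3c2OC(=O)/C=C\c2ccc3OC(C)(C)C=Cc3c2O1 | intermediate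
18 | CNP0167575.1, (3S,4R,3'S,4'R) syn head-to-tail cyclobutane dimer of seselin (dihydrocoumarin numbering, all four cyclobutane hydrogens cis, configuration as in the SMILES) | CC1(C)C=Cc2c(ccc3c2OC(=O)[C@H]2[C@@H]3[C@H]3C(=O)Oc4c5c(ccc4[C@H]32)OC(C)(C)C=C5)O1 | target

**Step count and risks**

Total step count: 10. Longest linear sequence: 9 steps (steps 1 to 4 and 6 to 10; step 5 is the side branch from 3).

Steps most likely to fail:

Step 10. A Z-alkene may isomerise to E in the excited state or in the diradical before the second bond forms, and the diradical may cleave to two molecules of seselin. The strong Lewis acid may also ionise the tertiary allylic pyran ether, and the two helical conformers may be poorly discriminated. The fallback sets out from 10 and uses known chemistry. Seselin would be irradiated in CH2Cl2 in the presence of BF3·OEt2, the Lewis-acid-promoted photodimerisation of coumarins, which for the parent coumarin favours the syn head-to-tail dimer. This should give the racemic syn head-to-tail dimer F1 after chromatographic removal of other dimers. Preparative HPLC on a chiral stationary phase would then deliver 18, where the fallback rejoins the route.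

Step 8. Cyclo-oligomerisation may outrun ring closure, because the seco acid must fold with an s-cis aryl propiolate, and the activated Z-acid may isomerise to E through reversible conjugate addition of DMAP. The fallback sets out from 13 and avoids both the free phenol and the nucleophilic catalyst. The acid would be converted with cyanuric fluoride and pyridine in CH2Cl2 into the acyl fluoride F2. Slow addition of F2 to a catalytic amount of tetrabutylammonium difluorotriphenylsilicate in THF at high dilution would then trigger fluoride-catalysed acylation of the aryl silyl ether by the acyl fluoride. The phenoxide is released only as fast as it is consumed, and the fallback rejoins the route at 16, bypassing 14 and 15.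

Step 6. The coumarinate may relactonise or be acylated at the carboxylate instead of the phenoxide, and the acid chloride may be lost to adventitious hydroxide. The fallback sets out from 3 and 8 and builds the Z-alkene instead of borrowing it. Steglich esterification (DCC, DMAP cat., CH2Cl2) would give the 2-formylaryl propiolate F3. Still–Gennari olefination (allyl bis(2,2,2-trifluoroethyl)phosphonoacetate, KN(SiMe3)2, 18-crown-6, THF, −78 °C) would give the allyl Z-cinnamate F4. Removal of the allyl ester with Pd(PPh3)4 (zerovalent palladium) and PhSiH3 would return to the route at 13.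

**Further compounds**

F1 | step 10 | racemic syn head-to-tail photodimer of seselin (18 together with its mirror image) | CC1(C)C=Cc2c(ccc3c2OC(=O)[C@H]2[C@@H]3[C@H]3C(=O)Oc4c5c(ccc4[C@H]32)OC(C)(C)C=C5)O1.CC1(C)C=Cc2c(ccc3c2OC(=O)[C@@H]2[C@H]3[C@@H]3C(=O)Oc4c5c(ccc4[C@@H]32)OC(C)(C)C=C5)O1
F2 | step 8 | (Z)-3-{5-[(3-{5-[(tert-butyldimethylsilyl)oxy]-2,2-dimethyl-2H-chromen-6-yl}prop-2-ynoyl)oxy]-2,2-dimethyl-2H-chromen-6-yl}prop-2-enoyl fluoride | FC(=O)/C=C\c1ccc2OC(C)(C)C=Cc2c1OC(=O)C#Cc1ccc2OC(C)(C)C=Cc2c1O[Si](C)(C)C(C)(C)C
F3 | step 6 | 6-formyl-2,2-dimethyl-2H-chromen-5-yl 3-{5-[(tert-butyldimethylsilyl)oxy]-2,2-dimethyl-2H-chromen-6-yl}prop-2-ynoate | O=Cc1ccc2OC(C)(C)C=Cc2c1OC(=O)C#Cc1ccc2OC(C)(C)C=Cc2c1O[Si](C)(C)C(C)(C)C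
F4 | step 6 | prop-2-en-1-yl (Z)-3-{5-[(3-{5-[(tert-butyldimethylsilyl)oxy]-2,2-dimethyl-2H-chromen-6-yl}prop-2-ynoyl)oxy]-2,2-dimethyl-2H-chromen-6-yl}prop-2-enoate | C=CCOC(=O)/C=C\c1ccc2OC(C)(C)C=Cc2c1OC(=O)C#Cc1ccc2OC(C)(C)C=Cc2c1O[Si](C)(C)C(C)(C)C
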